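At 10 h, the time of reading, delta and eta are to be judged, but the earlier runs stop at 8.00 h.

| setting | midnight | spring | delta | eta |
|---|---|---|---|---|
| solid substrate | 26 mM | 26 mM | 26 mM | 26 mM |
| reagent | 0.70 equiv | 0.70 equiv | 0.700 equiv | 0.700 equiv |
| scavenger | 1.4 equiv | 2.2 equiv | 1.00 equiv | 1.50 equiv |
| free catalyst | 2.6 mol% | 2.6 mol% | 2.6 mol% | 2.6 mol% |
| remark | run made earlier | run made earlier |  |  |
| time |  |  | 10 h | 10 h |

| run | time / h | solid substrate / % | product / % |
|---|---|---|---|
| midnight | 0.500 | 99.3 | 1.6 |
| midnight | 0.833 | 97.9 | 0 |
| midnight | 1.33 | 96.5 | 0 |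
| midnight | 2.00 | 96.1 | 2.1 |
| midnight | 3.00 | 93.5 | 1.6 |
| midnight | 5.00 | 92.1 | 2.3 |
| midnight | 8.00 | 87.7 | 4.7 |
| spring | 0.417 | 99.7 | 0 |
| spring | 1.00 | 98.5 | 1.1 |
| spring | 2.00 | 95.3 | 0.8 |
| spring | 3.00 | 95.1 | 2.1 |
| spring | 4.00 | 93.2 | 1.6 |
| spring | 6.00 | 91.7 | 3.4 |
| spring | 8.00 | 87.6 | 5.7 |

(readings scatter by 1 percentage point)

1. part of the solid substrate that has reacted (what has only dissolved counts as not reacted) at the end, delta
2. part of the solid substrate that has reacted (what has only dissolved counts as not reacted) at the end, eta
3. what raising the equivalents of scavenger from its lowest to its highest value here does to the part of the solid substrate that has reacted (what has only dissolved counts as not reacted) (changes below 5 percentage points count as none) (no change / it falls / it rises)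

- as a solid, counted per litre of solution: solid substrate
- at the start none of the solid substrate is in solution
- what has only dissolved of solid substrate counts as not reacted

Two colleagues begin from the same reckoning. In midnight and spring the solid fell to 87.7% and 87.6% by 8.00 h, so it left at 0.401 mM h⁻¹. This is the mean crawl: solid lost per litre and hour, averaged over a run. Replacing the curve by this mean costs little: for 5.00 h in midnight it gives 7.72% lost, and 7.90% was read. The solid readings at 1.4 equiv and 2.2 equiv of scavenger end 0.1 percentage points apart. Carried to 10 h, the crawl takes 15.4% of the solid.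

The first colleague says that what leaves the solid has reacted, and so expects 15.4%. The second points to the gap between solid lost and product at 8.00 h, which averages 7.2 points, larger than the scatter of 1 point. The forecast takes this side, with 7% for delta, 7% for eta and no change, holding that the "remaining 7% or so is therefore dissolved, unreacted substrate". My own reckoning subtracts that gap from the crawl and gets 8.29%, higher than the forecast. It takes the gap as it stood at 8.00 h.

Delta gives 8.40%, eta gives 8.40%, and the trend is no change, so the second colleague stands. In eta at 10.0 h, 6.66% of the charge is still dissolved as starting material. Reacted and dissolved together come to 15.1%, beside the 15.4% from the crawl.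

    scavenger + released group → scavenged by-product (k = 0.0385 M⁻¹ s⁻¹)
    reagent + catalyst intermediate B ⇌ catalyst intermediate C (K = 35.2 M⁻¹, k = 3.05 M⁻¹ s⁻¹)
    catalyst intermediate E → spent catalyst (k = 2.19 × 10⁻⁵ s⁻¹)
    catalyst intermediate C → released group + catalyst intermediate D (k = 0.00449 s⁻¹)
    catalyst intermediate E → free catalyst + product (k = 0.00816 s⁻¹)
    starting material + free catalyst ⇌ catalyst intermediate A (K = 23.0 M⁻¹, k = 0.240 M⁻¹ s⁻¹)
    catalyst intermediate D → catalyst intermediate E (k = 0.00146 s⁻¹)
    catalyst intermediate A → catalyst intermediate B (k = 0.00583 s⁻¹)
    solid substrate ⇌ starting material, rate k9*(cs9 - [starting material]) while solid is left; crystals form when [starting material] > cs9 (solubility = 4.00 mM, k = 3.94 × 10⁻⁵ s⁻¹)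
    reagent + released group ⇌ idle adduct, settled at all times (K = 170 M⁻¹)

Take the same crawl per litre to a neighbour of eta charged with 100 mM of solid, its equivalents and loadings held: it gives 4.01% lost by 10 h. The computed flask loses 4.88% of its solid and has 4.24% reacted, with 0.637% dissolved against 6.66% in eta, and this is where the first colleague's view comes close.

All runs were generated by integration on assumed constants; noise was put on by code.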